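**Retrosynthetic overview**

1. The target comes from its hydroquinone dimethyl ether by oxidative demethylation and reduction; the side-chain ketone comes from oxidation of a carbinol, and the enone arm from addition of an (E)-alkenyllithium to a non-enolisable δ-lactone.
2. That δ-lactone comes from oxidative lactonisation of a 1,5-diol, made by allylboration of a lactol with an α-substituted methallyl boronate; this forms the CH(OH)–CH2 bond and the Z-trisubstituted alkene.
3. The lactol comes from a δ-lactone formed in the key step: a metal-free, catalytic enantioselective Baeyer–Villiger desymmetrisation of meso cis-1,5-dimethylbicyclo[3.3.0]octan-3-one, which fixes both quaternary centres.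
4. The meso ketone comes from mono-deoxygenation of the commercial meso 3,7-dione; the boronate comes from a three-component conjunctive coupling (aryl bromide, vinyl boronate, isopropenyl Grignard).
5. Ring order: no carbocycle is built. The cyclopentane is one ring of the purchased dione; the other ring is expanded to a δ-lactone (step 2), opened (step 7), re-closed as the transposed δ-lactone (step 8) and opened for good (step 10).

Assumption: the six compounds marked as starting materials in the list are catalogue chemicals, and the sense of induction of the new catalyst in step 2 is fixed by choosing the catalyst antipode in a first screen.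

**Route**

Step 1
Reactants: 1 cis-1,5-dimethylbicyclo[3.3.0]octane-3,7-dione (meso; both methyls on the same face at the ring-fusion carbons); 2 p-toluenesulfonyl hydrazide
Product: 4 cis-1,5-dimethylbicyclo[3.3.0]octan-3-one (1R,5S; meso), via mono-tosylhydrazone 3 (not isolated)
Conditions: 2 (1.0 equiv), EtOH, 60 °C; evaporate; catecholborane (1.1 equiv), CHCl3, −10 °C; NaOAc·3H2O, reflux
Reagents that add atoms: none
Why: Tosylhydrazone deoxygenation (a mild Wolff–Kishner equivalent): catecholborane reduces the C=N bond and acetate triggers loss of sulfinate and N2, so one equivalent of hydrazide gives the statistical mono-deoxygenation (about 40–45% expected, dione recoverable) and the product is still meso.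

Step 2
Reactants: 4 cis-1,5-dimethylbicyclo[3.3.0]octan-3-one
Product: 5 (4aR,7aR)-4a,7a-dimethylhexahydrocyclopenta[c]pyran-3(1H)-one (cis-fused δ-lactone; carbonyl next to the CH2 on C-4a, ring oxygen next to the CH2 on C-7a)
Conditions: chiral BINOL-derived imidodiphosphorimidate acid IDPi–H (3 mol%, silylated in situ), Me3SiOOSiMe3 (1.3 equiv), PhMe, −60 °C, 48 h
Reagents that add atoms: bis(trimethylsilyl) peroxide, C[Si](C)(C)OO[Si](C)(C)C
Why: Proposed new method: a silylium-type Baeyer–Villiger oxidation under chiral counteranion control. The peroxide silylates the acid to Me3Si–X*, which activates the ketone for addition of Me3SiOOSiMe3 to a silylated Criegee adduct. A second silyl transfer to the distal peroxide oxygen makes (Me3Si)2O the leaving group. The confined chiral anion paired with this cation decides which of the two enantiotopic ring methylenes lies antiperiplanar to the O–O bond and migrates (C-4, on the side of the S bridgehead), so the meso ketone is desymmetrised and both quaternary carbons are fixed as R in one event. The closest known chemistry is the racemic Me3SiOSO2CF3-catalysed Baeyer–Villiger oxidation with bis(trimethylsilyl) peroxide and the chiral-phosphoric-acid/H2O2 desymmetrisation of 3-substituted cyclobutanones; neither has been shown as an enantioselective oxidation of a cyclopentanone.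

Step 3
Reactants: 5 (4aR,7aR)-4a,7a-dimethylhexahydrocyclopenta[c]pyran-3(1H)-one
Product: 6 (4aR,7aR)-4a,7a-dimethyloctahydrocyclopenta[c]pyran-3-ol (lactol, both anomers)
Conditions: iBu2AlH (1.1 equiv), CH2Cl2, −78 °C
Reagents that add atoms: none
Why: Partial reduction of a δ-lactone stops at the aluminium hemiacetal at −78 °C and leaves the quaternary centres untouched.

Step 4
Reactants: 7 4-methoxy-2-methylphenol
Product: 8 2-bromo-4-methoxy-6-methylphenol
Conditions: NBS (1.0 equiv), MeCN, 0 °C
Reagents that add atoms: N-bromosuccinimide, O=C1CCC(=O)N1Br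
Why: Electrophilic aromatic bromination goes ortho to the free hydroxyl, the only open activated position (para carries OMe, the other ortho position carries methyl).

Step 5
Reactants: 8 2-bromo-4-methoxy-6-methylphenol
Product: 9 1-bromo-2,5-dimethoxy-3-methylbenzene
Conditions: MeI, K2CO3, acetone, reflux
Reagents that add atoms: iodomethane, CI
Why: Williamson O-methylation of the phenoxide gives a hydroquinone dimethyl ether that survives organometallics and oxidations until step 12.

Step 6
Reactants: 9 1-bromo-2,5-dimethoxy-3-methylbenzene; 10 4,4,5,5-tetramethyl-2-vinyl-1,3,2-dioxaborolane; 11 isopropenylmagnesium bromide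
Product: 13 2-[1-(2,5-dimethoxy-3-methylphenyl)-3-methylbut-3-en-2-yl]-4,4,5,5-tetramethyl-1,3,2-dioxaborolane (configuration at the boron-bearing carbon immaterial), via borate complex 12 (not isolated)
Conditions: 10 + 11, THF, 0 °C to rt; then 9, Pd(OAc)2 (3 mol%), MandyPhos (3.6 mol%, either antipode), NaOSO2CF3 (2 equiv), THF/DMSO, 60 °C
Reagents that add atoms: none
Why: Conjunctive cross-coupling: the arylpalladium bromide from 9 binds the unhindered vinyl group of borate 12 and triggers a 1,2-metallate shift of the isopropenyl group from boron to the α-carbon, and reductive elimination joins the aryl group to the terminal CH2; the boron-bearing stereocentre is destroyed in step 7.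

Step 7
Reactants: 6 (4aR,7aR)-4a,7a-dimethyloctahydrocyclopenta[c]pyran-3-ol; 13 the allylic boronate (1.8 equiv)
Product: 14 (4Z)-6-(2,5-dimethoxy-3-methylphenyl)-1-[(1R,2R)-2-(hydroxymethyl)-1,2-dimethylcyclopentyl]-4-methylhex-4-en-2-ol (both C-2 epimers)
Conditions: PhMe, 70 °C, 36 h; aqueous work-up
Reagents that add atoms: none
Why: Allylboration through a closed chair (Zimmerman–Traxler) transition state on the open hydroxy-aldehyde tautomer of 6: the boronate adds through its CH2 terminus, and the arylmethyl α-substituent sits axial to avoid A(1,2) strain with the β-methyl group and the pinacolate, which gives the Z-trisubstituted alkene; the new carbinol centre is uncontrolled and is oxidised away in step 11.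

Step 8
Reactants: 14 the Z-configured 1,5-diol
Product: 15 (4aR,7aR)-3-[(2Z)-4-(2,5-dimethoxy-3-methylphenyl)-2-methylbut-2-en-1-yl]-4a,7a-dimethylhexahydrocyclopenta[c]pyran-1(3H)-one (both C-3 epimers)
Conditions: TEMPO (20 mol%), PhI(OAc)2 (2.5 equiv), CH2Cl2, rt
Reagents that add atoms: none
Why: Oxidative lactonisation of a 1,5-diol: the oxoammonium salt oxidises the primary alcohol in preference to the secondary one, the aldehyde is trapped as the six-membered lactol and oxidised on to the δ-lactone, whose carbonyl now sits on the quaternary carbon.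

Step 9
Reactants: 16 2-methylbut-3-yn-2-ol
Product: 17 (3E)-2-methyl-4-(tributylstannyl)but-3-en-2-ol
Conditions: Bu3SnH (1.1 equiv), PdCl2(PPh3)2 (1 mol%), THF, rt
Reagents that add atoms: tributyltin hydride, CCCC[SnH](CCCC)CCCC
Why: Palladium-catalysed syn-hydrostannation places tin on the terminal carbon, away from the tertiary carbinol, and so gives the E-alkenylstannane.

Step 10
Reactants: 15 the transposed δ-lactone; 17 (3E)-2-methyl-4-(tributylstannyl)but-3-en-2-ol (1.3 equiv)
Product: 19 (2E)-1-[(1R,2R)-2-[(4Z)-6-(2,5-dimethoxy-3-methylphenyl)-2-hydroxy-4-methylhex-4-en-1-yl]-1,2-dimethylcyclopentyl]-4-hydroxy-4-methylpent-2-en-1-one (both carbinol epimers; in equilibrium with its cyclic hemiketal), via dilithio alkenyl alkoxide 18 (not isolated)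
Conditions: 17, nBuLi (2.0 equiv per 17), THF, −78 to −30 °C; then 15, −78 to −40 °C; AcOH quench at −78 °C
Reagents that add atoms: none
Why: Tin–lithium exchange keeps the E geometry, and the alkenyllithium adds once to the non-enolisable lactone carbonyl because the cyclic lithium hemiketalate survives until the cold quench (acyl substitution of a lactone by an organolithium), which releases the E-enone and the side-chain carbinol.

Step 11
Reactants: 19 the δ-hydroxy enone
Product: 20 (4Z)-6-(2,5-dimethoxy-3-methylphenyl)-1-[(1R,2R)-2-[(2E)-4-hydroxy-4-methylpent-2-enoyl]-1,2-dimethylcyclopentyl]-4-methylhex-4-en-2-one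
Conditions: Dess–Martin periodinane (1.3 equiv), CH2Cl2, 0 °C to rt
Reagents that add atoms: none
Why: Dess–Martin oxidation converts the only secondary alcohol to the ketone without base, so the β,γ-alkene neither moves into conjugation nor loses its Z geometry, and the tertiary alcohol is inert.

Step 12
Reactants: 20 the dimethyl ether of the target
Product: 22 (4Z)-6-(2,5-dihydroxy-3-methylphenyl)-1-[(1R,2R)-2-[(2E)-4-hydroxy-4-methylpent-2-enoyl]-1,2-dimethylcyclopentyl]-4-methylhex-4-en-2-one (target), via quinone 21 (not isolated)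
Conditions: (NH4)2Ce(NO3)6 (2.2 equiv), MeCN/H2O, 0 °C, 15 min; then aq Na2S2O4, EtOAc, rt
Reagents that add atoms: water, O
Why: Oxidative demethylation of the para-dimethoxyarene gives the para-quinone (its oxygens come from water) and dithionite reduces only the quinone to the hydroquinone, leaving the enone, the skipped alkene and both quaternary centres untouched.

**Compound list**

1 | cis-1,5-dimethylbicyclo[3.3.0]octane-3,7-dione (meso) | O=C1C[C@@]2(C)CC(=O)C[C@@]2(C)C1 | starting material
2 | p-toluenesulfonyl hydrazide | Cc1ccc(cc1)S(=O)(=O)NN | starting material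
3 | mono-tosylhydrazone of 1 (C=N geometry not defined) | Cc1ccc(cc1)S(=O)(=O)NN=C1C[C@@]2(C)CC(=O)C[C@@]2(C)C1 | intermediate
4 | cis-(1R,5S)-1,5-dimethylbicyclo[3.3.0]octan-3-one (meso) | O=C1C[C@@]2(C)CCC[C@@]2(C)C1 | intermediate
5 | (4aR,7aR)-4a,7a-dimethylhexahydrocyclopenta[c]pyran-3(1H)-one | O=C1C[C@@]2(C)CCC[C@@]2(C)CO1 | intermediate
6 | (4aR,7aR)-4a,7a-dimethyloctahydrocyclopenta[c]pyran-3-ol (anomer mixture) | OC1C[C@@]2(C)CCC[C@@]2(C)CO1 | intermediate
7 | 4-methoxy-2-methylphenol | COc1ccc(O)c(C)c1 | starting material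
8 | 2-bromo-4-methoxy-6-methylphenol | COc1cc(C)c(O)c(Br)c1 | intermediate
9 | 1-bromo-2,5-dimethoxy-3-methylbenzene | COc1cc(C)c(OC)c(Br)c1 | intermediate
10 | 4,4,5,5-tetramethyl-2-vinyl-1,3,2-dioxaborolane | C=CB1OC(C)(C)C(C)(C)O1 | starting material
11 | isopropenylmagnesium bromide | CC(=C)[Mg]Br | starting material
12 | bromomagnesium isopropenyl(pinacolato)vinylborate | C=C[B-]1(C(C)=C)OC(C)(C)C(C)(C)O1.[Mg+]Br | intermediate
13 | 2-[1-(2,5-dimethoxy-3-methylphenyl)-3-methylbut-3-en-2-yl]-4,4,5,5-tetramethyl-1,3,2-dioxaborolane (C–B centre undefined) | COc1cc(C)c(OC)c(CC(B2OC(C)(C)C(C)(C)O2)C(C)=C)c1 | intermediate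
14 | (4Z)-6-(2,5-dimethoxy-3-methylphenyl)-1-[(1R,2R)-2-(hydroxymethyl)-1,2-dimethylcyclopentyl]-4-methylhex-4-en-2-ol (C-2 epimers) | C/C(=C/Cc1cc(OC)cc(C)c1OC)CC(O)C[C@@]1(C)CCC[C@@]1(C)CO | intermediate
15 | (4aR,7aR)-3-[(2Z)-4-(2,5-dimethoxy-3-methylphenyl)-2-methylbut-2-en-1-yl]-4a,7a-dimethylhexahydrocyclopenta[c]pyran-1(3H)-one (C-3 epimers) | C/C(=C/Cc1cc(OC)cc(C)c1OC)CC1C[C@@]2(C)CCC[C@@]2(C)C(=O)O1 | intermediate
16 | 2-methylbut-3-yn-2-ol | CC(C)(O)C#C | starting material
17 | (3E)-2-methyl-4-(tributylstannyl)but-3-en-2-ol | CCCC[Sn](CCCC)(CCCC)/C=C/C(C)(C)O | intermediate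
18 | lithium (3E)-4-lithio-2-methylbut-3-en-2-olate | [Li]/C=C/C(C)(C)O[Li] | intermediate
19 | (2E)-1-[(1R,2R)-2-[(4Z)-6-(2,5-dimethoxy-3-methylphenyl)-2-hydroxy-4-methylhex-4-en-1-yl]-1,2-dimethylcyclopentyl]-4-hydroxy-4-methylpent-2-en-1-one (carbinol epimers) | C/C(=C/Cc1cc(OC)cc(C)c1OC)CC(O)C[C@@]1(C)CCC[C@@]1(C)C(=O)/C=C/C(C)(C)O | intermediate
20 | (4Z)-6-(2,5-dimethoxy-3-methylphenyl)-1-[(1R,2R)-2-[(2E)-4-hydroxy-4-methylpent-2-enoyl]-1,2-dimethylcyclopentyl]-4-methylhex-4-en-2-one | C/C(=C/Cc1cc(OC)cc(C)c1OC)CC(=O)C[C@@]1(C)CCC[C@@]1(C)C(=O)/C=C/C(C)(C)O | intermediate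
21 | 2-[(2Z)-6-{(1R,2R)-2-[(2E)-4-hydroxy-4-methylpent-2-enoyl]-1,2-dimethylcyclopentyl}-3-methyl-5-oxohex-2-en-1-yl]-6-methylcyclohexa-2,5-diene-1,4-dione | C/C(=C/CC1=CC(=O)C=C(C)C1=O)CC(=O)C[C@@]1(C)CCC[C@@]1(C)C(=O)/C=C/C(C)(C)O | intermediate
22 | (4Z)-6-(2,5-dihydroxy-3-methylphenyl)-1-[(1R,2R)-2-[(2E)-4-hydroxy-4-methylpent-2-enoyl]-1,2-dimethylcyclopentyl]-4-methylhex-4-en-2-one | C/C(=C/Cc1cc(O)cc(C)c1O)CC(=O)C[C@@]1(C)CCC[C@@]1(C)C(=O)/C=C/C(C)(C)O | target

**Step count and risks**

Total step count: 12. Longest linear sequence: 8 steps (1, 2, 3, 7, 8, 10, 11, 12).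

The three steps most likely to fail:

Step 2 (the proposed new reaction). The unstrained cyclopentanone may react slowly or with low enantioselectivity. The fallback uses known chemistry and sets out from 4. Enantiotopic deprotonation with the C2-symmetric chiral base LiN[CH(Me)Ph]2 (of the handedness that delivers the drawn enol ether) in the presence of Me3SiCl and LiCl in THF at −100 °C gives trimethyl{[(3aS,6aR)-3a,6a-dimethyl-1,3a,4,5,6,6a-hexahydropentalen-2-yl]oxy}silane F1. Ozonolysis (O3, CH2Cl2/MeOH, −78 °C) with NaBH4 work-up gives 2-[(1R,2R)-2-(hydroxymethyl)-1,2-dimethylcyclopentyl]acetic acid F2, which closes with catalytic TsOH in toluene to lactone 5, where the route is re-joined.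

Step 6. Direct Suzuki coupling or migration of the wrong alkenyl group may compete with the conjunctive pathway. The fallback sets out from 9. Magnesium in THF gives (2,5-dimethoxy-3-methylphenyl)magnesium bromide F3, which opens 2-methyl-2-vinyloxirane in the SN2' sense under CuI catalysis at −30 °C to give (2E)-4-(2,5-dimethoxy-3-methylphenyl)-2-methylbut-2-en-1-ol F4; any Z isomer can be carried along because the geometry is erased next. ClCO2Me and pyridine give (2E)-4-(2,5-dimethoxy-3-methylphenyl)-2-methylbut-2-en-1-yl methyl carbonate F5, and γ-selective borylation (B2pin2, CuCl/Xantphos/KOtBu catalyst, THF) returns to boronate 13.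

Step 7. The hindered lactol may open too slowly for the hindered boronate, or the Z:E ratio may erode. The fallback replaces the allylboration by a stereoretentive alkenyl–epoxide coupling and sets out from 6. Wittig methylenation (Ph3P=CH2, THF) gives [(1R,2R)-1,2-dimethyl-2-(prop-2-en-1-yl)cyclopentyl]methanol F6, and mCPBA/NaHCO3 gives {(1R,2R)-1,2-dimethyl-2-[(oxiran-2-yl)methyl]cyclopentyl}methanol F7 as an epimer mixture. In parallel, but-2-yn-1-ol is treated with NaAlH2(OCH2CH2OMe)2 and then I2 to give (2Z)-3-iodobut-2-en-1-ol F8; CBr4/PPh3 gives (2Z)-1-bromo-3-iodobut-2-ene F9; coupling with the Grignard reagent from 9 (made as in the fallback for step 6, CuI catalyst) gives 1-[(2Z)-3-iodobut-2-en-1-yl]-2,5-dimethoxy-3-methylbenzene F10. Iodine–magnesium exchange with iPrMgCl·LiCl gives chloro[(2Z)-4-(2,5-dimethoxy-3-methylphenyl)but-2-en-2-yl]magnesium F11 with retention, and its CuI-catalysed opening of the lithium alkoxide of the epoxy alcohol at the terminal carbon returns to diol 14.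

Further compounds
F1 | step 2 | trimethyl{[(3aS,6aR)-3a,6a-dimethyl-1,3a,4,5,6,6a-hexahydropentalen-2-yl]oxy}silane | C[Si](C)(C)OC1C[C@@]2(C)CCC[C@@]2(C)C=1
F2 | step 2 | 2-[(1R,2R)-2-(hydroxymethyl)-1,2-dimethylcyclopentyl]acetic acid | OC(=O)C[C@@]1(C)CCC[C@@]1(C)CO
F3 | step 6 | (2,5-dimethoxy-3-methylphenyl)magnesium bromide | COc1cc(C)c(OC)c([Mg]Br)c1
F4 | step 6 | (2E)-4-(2,5-dimethoxy-3-methylphenyl)-2-methylbut-2-en-1-ol | C/C(=C\Cc1cc(OC)cc(C)c1OC)CO
F5 | step 6 | (2E)-4-(2,5-dimethoxy-3-methylphenyl)-2-methylbut-2-en-1-yl methyl carbonate | C/C(=C\Cc1cc(OC)cc(C)c1OC)COC(=O)OC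
F6 | step 7 | [(1R,2R)-1,2-dimethyl-2-(prop-2-en-1-yl)cyclopentyl]methanol | C=CC[C@@]1(C)CCC[C@@]1(C)CO
F7 | step 7 | {(1R,2R)-1,2-dimethyl-2-[(oxiran-2-yl)methyl]cyclopentyl}methanol (oxirane epimers) | C1OC1C[C@@]2(C)CCC[C@@]2(C)CO
F8 | step 7 | (2Z)-3-iodobut-2-en-1-ol | OC/C=C(\I)C
F9 | step 7 | (2Z)-1-bromo-3-iodobut-2-ene | BrC/C=C(\I)C
F10 | step 7 | 1-[(2Z)-3-iodobut-2-en-1-yl]-2,5-dimethoxy-3-methylbenzene | COc1cc(C)c(OC)c(C/C=C(\I)C)c1
F11 | step 7 | chloro[(2Z)-4-(2,5-dimethoxy-3-methylphenyl)but-2-en-2-yl]magnesium | COc1cc(C)c(OC)c(C/C=C(\[Mg]Cl)C)c1
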